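**Abbreviations and locants.** TBDPS = tert-butyldiphenylsilyl; TIPS = triisopropylsilyl; Ar = 3-methoxy-4-(TIPS-oxy)phenyl; SC = (1S)-2-(TBDPS-oxy)-1-{4-[3-(TBDPS-oxy)propyl]-2-methoxyphenoxy}ethyl; DBU = 1,8-diazabicyclo[5.4.0]undec-7-ene; IBX = 2-iodoxybenzoic acid. Locants C1–C10, C1′ and C2′ follow the 2-oxaspiro[4.5]decane skeleton of target 34 (ring A: C1, O2, C3, C4, C5; ring B: C5–C10).

## The problem

Target 34 is a 2-oxaspiro[4.5]deca-6,9-dien-8-one. Tetrahydrofuran ring A (C1, O2, C3, C4, C5) shares spiro C5 with cyclohexadienone ring B (C5–C10, carbonyl at C8, methoxy on C7). C1 bears a two-carbon chain (C1′ with an aryloxy group, C2′ a CH2OH), C3 a guaiacyl group and C4 a CH2OH.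

There are five stereocentres. C1 (S), C3 (S) and C4 (R) alternate around ring A: the C1 chain and the C4 hydroxymethyl lie on one face, the aryl group on the other. C1′ (S) is syn to the C1 oxygen. Spiro C5 (S) is stereogenic only because the C6–C7 arm of ring B carries the methoxy group, and that arm lies on the face of the C4 hydroxymethyl.

The C1/C1′ pair is partly exocyclic and cannot be controlled from the ring, so it needs an external controller. C4 sits alpha to a carboxyl-level carbon in any sensible precursor and can be equilibrated trans to the C3 aryl group. The C4 hydroxymethyl can reach only the syn enone arm of ring B and can therefore fix C5.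

The cross-conjugated alpha-methoxy dienone will not survive hydride, nucleophilic base or strong acid. The para-oxygenated benzylic ether C3–O2 is opened by acid and one-electron oxidants. Ring B should therefore stay at the ketal or ketone level until late, and the last deprotection must be mild.

The key step rests on the C3–C4 bond of ring A. It joins a benzylic carbon alpha to O2 (a vanillyl ether CH2 in an open precursor) to C4. C4 is flanked by quaternary C5, which has no hydrogen to migrate, and by a carboxyl-level carbon. C4 can therefore be a metal carbenoid from an alpha-diazo ester, with the C3–H bonds 1,5 to it through C5, C1 and O2.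

## Retrosynthesis

**34 to 33.** Only three Si–O bonds are cut. All hydroxyl protection is fluoride-labile so that the dienone, the enol ether and the phenol never meet base, hydride or strong acid at the end.

**33 to 30 (through 32 and 31).** The O–CH3 bond on C7 is cut to give diosphenol 32. That is the beta-elimination product of alpha-ketol 31, which comes from enolate hydroxylation of tricyclic ether 30. The C6–O bond of 30 records an oxa-Michael addition of the C4 hydroxymethyl. A direct epoxidation or alpha-functionalisation of a symmetrical dienone could not tell the two arms apart, whereas the tether can only reach the syn arm. The forward steps need enolisation of 30 at C7 only (guaranteed, since C5 is quaternary and C9 is sp2), an elimination driven by the acidic diosphenol, and methylation of that enol in the presence of a free primary alcohol.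

**30 to 24 (through 29, 28, 27, 26, 25).** The two ring B double bonds, the ketone and the C4 CH2OH are traced back to a ketal and an ester. The ester must be reduced before the dienone exists, and the alcohol is masked as an acetate (27, 28) during the dehydrogenation. Removing the acetate (29) triggers the oxa-Michael step, so the protecting group doubles as the switch. Ring B stays symmetrical until 30, and no C5 stereochemistry has to be carried before that.

**24 to 22 (key disconnection).** The C3–C4 bond is cut. Cutting O2–C3 or C5–C1 instead would need C3 as a preformed stereocentre and would not use the quaternary neighbour of C4. The C3–C4 cut turns C3 into the plain CH2 of a vanillyl ether. Precursor 22 has only two stereocentres (C1, C1′). The forward reaction must insert at the benzylic C–H, pick the correct one of two diastereotopic hydrogens, and deliver (after equilibration) the trans ester.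

**22 to 20.** The diazo group is removed to leave the CH2 of a tert-butyl ester. This ester has no second activating group, so a transient benzoyl group (21) is needed for diazo transfer.

**20 to 16 and 19.** The O2–CH2Ar bond is cut. Alkylation of the C1 hydroxyl is done with an imidate under traces of acid, because an alkoxide at C1 would lactonise onto the gamma ester. In 16 the C1 hydroxyl is the only free one.

**16 to 13 (through 15 and 14).** These are functional group changes only. One silylation covers both primary alcohols (15 to 16), the allyl group is hydroborated (14 to 15), and the auxiliary is removed reductively (13 to 14). The tert-butyl ester is chosen because it survives LiBH4 and resists attack by the neighbouring hydroxyl.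

**13 to 12 and 6.** The C1–C1′ bond is cut (aldol). This sets both acyclic stereocentres from a single auxiliary. Aldehyde 6 cannot enolise, and the aryl ether of C1′ is already in place, so no hindered etherification at C1′ is needed later.

**6, 12 and 19 to commercial materials.** The C5–C4 bond of 6 is made by alkylating the metalloenamine (4) of aldehyde 2 with bromoacetate 3; 2 comes from ester 1. Imide 12 comes from acid 9 and oxazolidinone 10, and 9 from eugenol 7 and bromoacetic acid 8. Imidate 19 comes from vanillyl alcohol 17 through silyl ether 18.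

## Roads not taken

**Alternative 1:** Diels-Alder spiroannulation. The cut is C5–C10 and C6–C7 of ring B. In the forward sense the siloxy diene A2 adds across the exocyclic alkene of the trans-disubstituted methylene lactone A1, and acid work-up gives spiro lactone cyclohexenone A3.
- Merits: the quaternary C5 and ring B arise in one cycloaddition. Approach anti to the C4 substituent puts the saturated C6–C7 arm syn to the C4 CH2O group, so later alpha′-oxygenation of the enone lands on C7 without any relay. For ring B and C5 this road is better than the chosen one, which spends steps 14 to 19 on the same task.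
- Weak points: C1 arrives as a lactone carbonyl. The C1′–C2′ chain with its aryl ether then has to be added to a lactol carbon beside a quaternary centre, creating C1 and C1′ with no reliable control, and the lactone must be reduced in the presence of an enone.
- Comparison: the chosen plan fixes C1 and C1′ by an auxiliary aldol before any ring exists, and pays for it with a longer ring B end game.

**Alternative 2:** Three-component oxonium ylide trapping. The cut is C1–C1′ and C1′–OAr at a late stage. A dirhodium carboxylate converts ethyl diazoacetate A5 and phenol A6 into an oxonium ylide, which adds to the oxocarbenium ion formed at C1 from lactol acetate A4, giving alpha-aryloxy ester A7.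
- Merits: it is the most convergent of the four plans. The complete methoxy dienone core, the phenol and the two-carbon unit are joined in one step, which would cut the linear sequence substantially.
- Weak points: C1 and C1′ are both formed in an intermolecular trapping, with a spiro neighbour whose two arms look alike, so up to four diastereomers are expected. Direct O–H insertion competes. The Lewis acid needed for ionisation threatens the benzylic C3–O2 ether. The ester of A7 would have to be reduced in the presence of the dienone.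
- Comparison: in step economy this road wins. The chosen plan offers controlled C1/C1′ stereochemistry and no hydride after the dienone is formed.

**Alternative 3:** Spirocyclopropyl dienone [3+2] annulation. The cut is O2–C3 and C5–C1. A rare-earth triflate Lewis acid opens spirocyclopropyl dienone A8 to a phenolate and a benzylic cation. The oxygen of ketoaldehyde A9 bonds to C3 and the phenolate para carbon bonds to the aldehyde carbon, closing ring A as 1-acyl spiro dienone A10.
- Merits: ring A and the spiro centre form in one step from two simple fragments, and ring B is already a dienone. To the spiro core this road is clearly shorter than the chosen plan.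
- Weak points: the closing C–C bond must dearomatise a phenolate, so O-attack or reversal is likely. C1 control is uncertain. Ring B is still symmetrical, so the same arm-selective methoxylation remains. The C1′ ketone must then be turned into a configured aryl ether by displacement at a hindered secondary carbon.
- Comparison: the chosen plan avoids any dearomatisation equilibrium and has the C1′ aryl ether and the C1/C1′ pair in place from step 5.

Key step: step 13

## Route

Assumption: the first-formed insertion product is written as the 3,4-cis ester 23, the usual kinetic outcome of carboxylate-catalysed insertions of this type; if the trans ester forms directly, the base treatment in step 13 changes nothing.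

Step 1
Reactants: 1 ethyl 1,4-dioxaspiro[4.5]decane-8-carboxylate
Product: 2 1,4-dioxaspiro[4.5]decane-8-carbaldehyde
Conditions: i-Bu2AlH (1.1 equiv), toluene, −78 °C; aq. KNaC4H4O6
Reagents that add atoms: none
Why: Partial ester reduction; at −78 °C the aluminium hemiacetal persists and releases the aldehyde on work-up, and the ketal is inert.

Step 2
Reactants: 2 1,4-dioxaspiro[4.5]decane-8-carbaldehyde; 3 tert-butyl bromoacetate
Product: 6 tert-butyl 2-(8-formyl-1,4-dioxaspiro[4.5]decan-8-yl)acetate, via cyclohexylimine 4 (not isolated), via C-alkylated imine 5 (not isolated)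
Conditions: c-C6H11NH2, MgSO4, CH2Cl2, 23 °C; LiN(i-Pr)2, THF, −78 → 0 °C; 3, −78 → 23 °C; aq. AcOH–NaOAc, 23 °C
Reagents that add atoms: water, O
Why: Metalloenamine alkylation; the aldimine is deprotonated at its only alpha position and the aza-enolate is C-alkylated by the alpha-bromo ester, building quaternary C5. Buffered hydrolysis returns the aldehyde without touching the ketal or the tert-butyl ester.

Step 3
Reactants: 7 eugenol (4-allyl-2-methoxyphenol); 8 bromoacetic acid
Product: 9 2-(4-allyl-2-methoxyphenoxy)acetic acid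
Conditions: NaOH, H2O, 90 °C; then HCl
Reagents that add atoms: none
Why: Williamson ether synthesis of the phenoxide with bromoacetate, the classical aryloxyacetic acid preparation; the allyl group does not isomerise under these aqueous conditions.

Step 4
Reactants: 9 2-(4-allyl-2-methoxyphenoxy)acetic acid; 10 (R)-4-benzyl-1,3-oxazolidin-2-one
Product: 12 (R)-3-[2-(4-allyl-2-methoxyphenoxy)acetyl]-4-benzyl-1,3-oxazolidin-2-one, via mixed pivalic anhydride 11 (not isolated)
Conditions: t-BuCOCl, Et3N, THF, −20 °C; then 10, LiCl, 23 °C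
Reagents that add atoms: none
Why: N-Acylation of the oxazolidinone through the mixed anhydride; attack occurs at the less hindered aryloxyacetyl carbonyl.

Step 5
Reactants: 12 (R)-3-[2-(4-allyl-2-methoxyphenoxy)acetyl]-4-benzyl-1,3-oxazolidin-2-one; 6 tert-butyl 2-(8-formyl-1,4-dioxaspiro[4.5]decan-8-yl)acetate
Product: 13 (R)-4-benzyl-3-[(2R,3S)-2-(4-allyl-2-methoxyphenoxy)-3-[8-(2-tert-butoxy-2-oxoethyl)-1,4-dioxaspiro[4.5]decan-8-yl]-3-hydroxypropanoyl]-1,3-oxazolidin-2-one
Conditions: n-Bu2BOTf, i-Pr2NEt, CH2Cl2, −78 → 0 °C; 6, −78 → 0 °C; pH 7 buffer, MeOH, H2O2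
Reagents that add atoms: none
Why: Oxazolidinone boron syn-aldol (Evans aldol); the Z boron enolate reacts through a closed chair transition state on the face away from the benzyl group of the (R)-auxiliary. This sets C1′ and C1 as the 2R,3S syn pair, which is the C1 (S), C1′ (S) pair of 34; aldehyde 6 cannot enolise.

Step 6
Reactants: 13 aldol adduct
Product: 14 tert-butyl 2-{8-[(1S,2S)-2-(4-allyl-2-methoxyphenoxy)-1,3-dihydroxypropyl]-1,4-dioxaspiro[4.5]decan-8-yl}acetate
Conditions: LiBH4, MeOH (1.1 equiv), THF, 0 °C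
Reagents that add atoms: none
Why: Reductive removal of the auxiliary; LiBH4 reduces the activated imide carbonyl to the primary alcohol and leaves the tert-butyl ester, which also resists the neighbouring hydroxyl.

Step 7
Reactants: 14 allyl diol
Product: 15 tert-butyl 2-{8-[(1S,2S)-1,3-dihydroxy-2-[4-(3-hydroxypropyl)-2-methoxyphenoxy]propyl]-1,4-dioxaspiro[4.5]decan-8-yl}acetate
Conditions: 9-BBN (4 equiv), THF, 0 → 23 °C; NaBO3·4H2O, H2O, 23 °C
Reagents that add atoms: sodium perborate, [Na+].[Na+].O[B-]1(O)OO[B-](O)(O)OO1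
Why: Anti-Markovnikov hydroboration–oxidation of the terminal alkene; the free hydroxyls only consume extra borane, and the mild perborate oxidation spares the tert-butyl ester.

Step 8
Reactants: 15 triol
Product: 16 tert-butyl 2-{8-[(1S,2S)-3-(TBDPS-oxy)-2-{4-[3-(TBDPS-oxy)propyl]-2-methoxyphenoxy}-1-hydroxypropyl]-1,4-dioxaspiro[4.5]decan-8-yl}acetate
Conditions: t-BuPh2SiCl (2.3 equiv), imidazole, DMF, 0 → 23 °C
Reagents that add atoms: tert-butylchlorodiphenylsilane, CC(C)(C)[Si](Cl)(c1ccccc1)c1ccccc1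
Why: Silylation selective by sterics; both primary hydroxyls react, the secondary C1 hydroxyl next to the quaternary carbon does not.

Step 9
Reactants: 17 vanillyl alcohol (4-(hydroxymethyl)-2-methoxyphenol)
Product: 18 [3-methoxy-4-(TIPS-oxy)phenyl]methanol
Conditions: NaH (1.0 equiv), THF, 0 °C; i-Pr3SiCl, 0 → 23 °C
Reagents that add atoms: chlorotriisopropylsilane, CC(C)[Si](Cl)(C(C)C)C(C)C
Why: One equivalent of NaH deprotonates only the much more acidic phenol, and the phenoxide is silylated while the benzylic alcohol stays free.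

Step 10
Reactants: 18 [3-methoxy-4-(TIPS-oxy)phenyl]methanol
Product: 19 3-methoxy-4-(TIPS-oxy)benzyl 2,2,2-trichloroacetimidate
Conditions: Cl3CCN, DBU (10 mol %), CH2Cl2, 0 °C; used without chromatography
Reagents that add atoms: trichloroacetonitrile, N#CC(Cl)(Cl)Cl
Why: Base-catalysed addition of the benzylic alcohol to trichloroacetonitrile (imidate formation).

Step 11
Reactants: 16 alcohol; 19 imidate
Product: 20 tert-butyl 2-{8-[(1S,2S)-3-(TBDPS-oxy)-2-{4-[3-(TBDPS-oxy)propyl]-2-methoxyphenoxy}-1-(Ar-methoxy)propyl]-1,4-dioxaspiro[4.5]decan-8-yl}acetate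
Conditions: TfOH (2 mol %), CH2Cl2–cyclohexane, 4 Å sieves, −20 → 0 °C
Reagents that add atoms: none
Why: Acid-catalysed benzylation with a trichloroacetimidate; the electron-rich benzylic cation equivalent is captured by the C1 hydroxyl under traces of acid. Acid is used because an alkoxide would lactonise onto the gamma ester; no stereocentre is touched.

Step 12
Reactants: 20 vanillyl ether ester
Product: 22 tert-butyl 2-diazo-2-{8-[(1S,2S)-3-(TBDPS-oxy)-2-{4-[3-(TBDPS-oxy)propyl]-2-methoxyphenoxy}-1-(Ar-methoxy)propyl]-1,4-dioxaspiro[4.5]decan-8-yl}acetate, via 2-benzoyl ester 21 (not isolated)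
Conditions: LiN(i-Pr)2, THF, −78 °C; PhC(O)N(OMe)Me, −78 → 0 °C; aq. NH4Cl; then 4-O2NC6H4SO2N3, DBU, MeCN, 0 → 23 °C
Reagents that add atoms: 4-nitrobenzenesulfonyl azide, [N-]=[N+]=NS(=O)(=O)c1ccc(cc1)[N+](=O)[O-]
Why: Deacylative (Regitz-type) diazo transfer; C-benzoylation of the ester enolate gives beta-keto ester 21, whose DBU enolate attacks the sulfonyl azide. The triazene fragments with transfer of benzoyl to the sulfonamide nitrogen, leaving the alpha-diazo ester.

Step 13
Reactants: 22 diazo ester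
Product: 24 tert-butyl (1S,3S,4S)-3-Ar-1-SC-8,8-(ethylenedioxy)-2-oxaspiro[4.5]decane-4-carboxylate, via 3,4-cis ester 23 (not isolated)
Conditions: dirhodium tetrakis[N-phthaloyl-tert-leucinate], Rh2(PTTL)4 (2 mol %, whichever antipode gives (3S)-23), CH2Cl2, −40 → 23 °C; evaporate; then KOt-Bu (0.5 equiv), t-BuOH–THF, 23 °C
Reagents that add atoms: none
Why: The catalyst extrudes N2 from 22 to give an electrophilic dirhodium carbenoid at C4; because C5 is quaternary there is no beta hydrogen and the usual 1,2-hydride shift is impossible. The carbenoid inserts through a concerted, asynchronous three-centre (hydride-transfer-like) transition state into a benzylic C–H bond of the vanillyl ether on O2, forming C4–C3 with retention at C3; the closest known reaction type is the dirhodium-catalysed intramolecular 1,5 C–H insertion of alpha-diazo esters next to an ether oxygen, which gives 2,3-disubstituted tetrahydrofurans and dihydrobenzofurans. Ring A closes as a five-membered ring by 1,5-insertion (C4, C5, C1, O2, C3) through a six-membered chair-like array that includes the migrating hydrogen. C3 is set by which diastereotopic benzylic hydrogen reacts: the chiral carboxylate ligand sphere must select the hydrogen that places the aryl group trans to the C1 side chain, and substrate bias is small because quaternary C5 removes much of the equatorial preference of the C1 substituent. C4 is set by thermodynamics: whatever the kinetic outcome (cis ester 23 expected), tert-butoxide in tert-butanol equilibrates the centre alpha to the ester to the trans ester 24 without transesterification. Site selectivity comes from the substrate: the benzylic ether C–H is activated by O2 and by the electron-rich arene, whereas the only other C–H 1,5 to the carbenoid (on C2′) is shielded by the TBDPS group and inductively deactivated by the aryloxy group on C1′, and the ring CH2 groups are only 1,3 or 1,4.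

Step 14
Reactants: 24 trans ester
Product: 26 (1S,3S,4R)-3-Ar-4-(hydroxymethyl)-1-SC-2-oxaspiro[4.5]decan-8-one, via hydroxy ketal 25 (not isolated)
Conditions: LiAlH4, THF, 0 → 40 °C; then 1 M HCl, THF, 23 °C
Reagents that add atoms: water, O
Why: Hydride reduction of the hindered tert-butyl ester to the C4 hydroxymethyl with all stereocentres fixed, then acetal hydrolysis of the dioxolane in the acidic work-up; the TBDPS ethers and the aryl TIPS ether tolerate dilute acid.

Step 15
Reactants: 26 hydroxy ketone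
Product: 27 [(1S,3S,4R)-3-Ar-8-oxo-1-SC-2-oxaspiro[4.5]decan-4-yl]methyl acetate
Conditions: Ac2O, pyridine, 23 °C
Reagents that add atoms: acetic anhydride, CC(=O)OC(C)=O
Why: Acetylation of the only free hydroxyl, so that the oxidant of the next step cannot oxidise it.

Step 16
Reactants: 27 keto acetate
Product: 28 [(1S,3S,4R)-3-Ar-8-oxo-1-SC-2-oxaspiro[4.5]deca-6,9-dien-4-yl]methyl acetate
Conditions: IBX, 4-methoxypyridine N-oxide, DMSO, 25 → 40 °C
Reagents that add atoms: none
Why: IBX dehydrogenation of a ketone, carried out twice on the 4,4-disubstituted cyclohexanone, gives the cross-conjugated dienone; the N-oxide complex allows near-ambient temperature, which protects the electron-rich benzylic positions. Ring B is still symmetrical.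

Step 17
Reactants: 28 dienone acetate
Product: 30 (1S,3S,4R,5S,6R)-3-Ar-1-SC-2-oxaspiro[4.5]dec-9-en-8-one with the C4 CH2–O bridge bonded to C6 (cis-fused tetrahydrofuran), via dienone alcohol 29 (not isolated)
Conditions: K2CO3, MeOH, 0 → 23 °C
Reagents that add atoms: none
Why: Methanolysis of the acetate frees the C4 hydroxymethyl, which adds in a 5-exo-trig oxa-Michael reaction to C6 of the syn arm, the only enone carbon it can reach (a trans-fused bicyclo[3.3.0] system is impossible). This cis-fused closure differentiates the two arms and thereby sets C5.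

Step 18
Reactants: 30 tricyclic keto ether
Product: 31 7-hydroxy derivative of 30 (1S,3S,4R,5S,6S; either C7 epimer)
Conditions: KN(SiMe3)2, THF, −78 °C; 2-(phenylsulfonyl)-3-phenyloxaziridine, −78 °C; AcOH
Reagents that add atoms: 2-(phenylsulfonyl)-3-phenyloxaziridine, O=S(=O)(N1OC1c1ccccc1)c1ccccc1
Why: Enolate alpha-hydroxylation with an N-sulfonyloxaziridine; the ketone can enolise only toward C7, and retro-Michael opening of the enolate is harmless because re-addition regenerates the same enolate. The C7 configuration is irrelevant.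

Step 19
Reactants: 31 alpha-ketol
Product: 33 (1S,3S,4R,5S)-3-Ar-4-(hydroxymethyl)-7-methoxy-1-SC-2-oxaspiro[4.5]deca-6,9-dien-8-one, via diosphenol 32 (not isolated)
Conditions: DBU, CH2Cl2, 23 °C; aq. NH4Cl; then Me3SiCHN2, i-Pr2NEt, MeOH–MeCN, 23 °C
Reagents that add atoms: (trimethylsilyl)diazomethane, C[Si](C)(C)C=[N+]=[N-]
Why: E1cB beta-elimination of the C6 ether oxygen from the alpha-ketol, driven by formation of the acidic diosphenol, restores the C6=C7 double bond and frees the C4 hydroxymethyl. The diazoalkane then methylates only the acidic enol hydroxyl, not the aliphatic alcohol, and the phenol is still silylated.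

Step 20
Reactants: 33 tris-silyl ether
Product: 34 (1S,3S,4R,5S)-3-(4-hydroxy-3-methoxyphenyl)-4-(hydroxymethyl)-1-{(1S)-2-hydroxy-1-[4-(3-hydroxypropyl)-2-methoxyphenoxy]ethyl}-7-methoxy-2-oxaspiro[4.5]deca-6,9-dien-8-one
Conditions: Bu4NF, AcOH, THF, 0 → 23 °C
Reagents that add atoms: none
Why: Fluoride cleaves the three Si–O bonds; acetic acid buffering keeps the dienone, the enol ether and the liberated phenol away from basic fluoride.

## Compound list

1 | ethyl 1,4-dioxaspiro[4.5]decane-8-carboxylate | CCOC(=O)C1CCC2(CC1)OCCO2 | starting material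
2 | 1,4-dioxaspiro[4.5]decane-8-carbaldehyde | O=CC1CCC2(CC1)OCCO2 | intermediate
3 | tert-butyl bromoacetate | CC(C)(C)OC(=O)CBr | starting material
4 | N-cyclohexyl-1-(1,4-dioxaspiro[4.5]decan-8-yl)methanimine | C1CCC(CC1)N=CC1CCC2(CC1)OCCO2 | intermediate (not isolated)
5 | tert-butyl 2-{8-[(cyclohexylimino)methyl]-1,4-dioxaspiro[4.5]decan-8-yl}acetate | CC(C)(C)OC(=O)CC1(C=NC2CCCCC2)CCC2(CC1)OCCO2 | intermediate (not isolated)
6 | tert-butyl 2-(8-formyl-1,4-dioxaspiro[4.5]decan-8-yl)acetate | CC(C)(C)OC(=O)CC1(C=O)CCC2(CC1)OCCO2 | intermediate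
7 | eugenol (4-allyl-2-methoxyphenol) | COc1cc(CC=C)ccc1O | starting material
8 | bromoacetic acid | OC(=O)CBr | starting material
9 | 2-(4-allyl-2-methoxyphenoxy)acetic acid | OC(=O)COc1ccc(CC=C)cc1OC | intermediate
10 | (R)-4-benzyl-1,3-oxazolidin-2-one | O=C1N[C@H](Cc2ccccc2)CO1 | starting material
11 | 2-(4-allyl-2-methoxyphenoxy)acetic pivalic anhydride | CC(C)(C)C(=O)OC(=O)COc1ccc(CC=C)cc1OC | intermediate (not isolated)
12 | (R)-3-[2-(4-allyl-2-methoxyphenoxy)acetyl]-4-benzyl-1,3-oxazolidin-2-one | C=CCc1ccc(OCC(=O)N2C(=O)OC[C@H]2Cc2ccccc2)c(OC)c1 | intermediate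
13 | (R)-4-benzyl-3-[(2R,3S)-2-(4-allyl-2-methoxyphenoxy)-3-[8-(2-tert-butoxy-2-oxoethyl)-1,4-dioxaspiro[4.5]decan-8-yl]-3-hydroxypropanoyl]-1,3-oxazolidin-2-one | CC(C)(C)OC(=O)CC1(CCC2(CC1)OCCO2)[C@H](O)[C@@H](Oc1ccc(CC=C)cc1OC)C(=O)N1C(=O)OC[C@H]1Cc1ccccc1 | intermediate
14 | tert-butyl 2-{8-[(1S,2S)-2-(4-allyl-2-methoxyphenoxy)-1,3-dihydroxypropyl]-1,4-dioxaspiro[4.5]decan-8-yl}acetate | CC(C)(C)OC(=O)CC1(CCC2(CC1)OCCO2)[C@H](O)[C@H](CO)Oc1ccc(CC=C)cc1OC | intermediate
15 | tert-butyl 2-{8-[(1S,2S)-1,3-dihydroxy-2-[4-(3-hydroxypropyl)-2-methoxyphenoxy]propyl]-1,4-dioxaspiro[4.5]decan-8-yl}acetate | CC(C)(C)OC(=O)CC1(CCC2(CC1)OCCO2)[C@H](O)[C@H](CO)Oc1ccc(CCCO)cc1OC | intermediate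
16 | tert-butyl 2-{8-[(1S,2S)-3-(TBDPS-oxy)-2-{4-[3-(TBDPS-oxy)propyl]-2-methoxyphenoxy}-1-hydroxypropyl]-1,4-dioxaspiro[4.5]decan-8-yl}acetate | CC(C)(C)OC(=O)CC1(CCC2(CC1)OCCO2)[C@H](O)[C@H](CO[Si](c1ccccc1)(c1ccccc1)C(C)(C)C)Oc1ccc(CCCO[Si](c2ccccc2)(c2ccccc2)C(C)(C)C)cc1OC | intermediate
17 | vanillyl alcohol (4-(hydroxymethyl)-2-methoxyphenol) | COc1cc(CO)ccc1O | starting material
18 | [3-methoxy-4-(triisopropylsilyloxy)phenyl]methanol | COc1cc(CO)ccc1O[Si](C(C)C)(C(C)C)C(C)C | intermediate
19 | 3-methoxy-4-(triisopropylsilyloxy)benzyl 2,2,2-trichloroacetimidate | COc1cc(COC(=N)C(Cl)(Cl)Cl)ccc1O[Si](C(C)C)(C(C)C)C(C)C | intermediate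
20 | tert-butyl 2-{8-[(1S,2S)-3-(TBDPS-oxy)-2-{4-[3-(TBDPS-oxy)propyl]-2-methoxyphenoxy}-1-(Ar-methoxy)propyl]-1,4-dioxaspiro[4.5]decan-8-yl}acetate | CC(C)(C)OC(=O)CC1(CCC2(CC1)OCCO2)[C@H](OCc1ccc(O[Si](C(C)C)(C(C)C)C(C)C)c(OC)c1)[C@H](CO[Si](c1ccccc1)(c1ccccc1)C(C)(C)C)Oc1ccc(CCCO[Si](c2ccccc2)(c2ccccc2)C(C)(C)C)cc1OC | intermediate
21 | 2-benzoyl derivative of 20 (tert-butyl 3-oxo-3-phenylpropanoate carrying the ring at C2; both C2 epimers) | CC(C)(C)OC(=O)C(C(=O)c1ccccc1)C1(CCC2(CC1)OCCO2)[C@H](OCc1ccc(O[Si](C(C)C)(C(C)C)C(C)C)c(OC)c1)[C@H](CO[Si](c1ccccc1)(c1ccccc1)C(C)(C)C)Oc1ccc(CCCO[Si](c2ccccc2)(c2ccccc2)C(C)(C)C)cc1OC | intermediate (not isolated)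
22 | tert-butyl 2-diazo-2-{8-[(1S,2S)-3-(TBDPS-oxy)-2-{4-[3-(TBDPS-oxy)propyl]-2-methoxyphenoxy}-1-(Ar-methoxy)propyl]-1,4-dioxaspiro[4.5]decan-8-yl}acetate | CC(C)(C)OC(=O)C(=[N+]=[N-])C1(CCC2(CC1)OCCO2)[C@H](OCc1ccc(O[Si](C(C)C)(C(C)C)C(C)C)c(OC)c1)[C@H](CO[Si](c1ccccc1)(c1ccccc1)C(C)(C)C)Oc1ccc(CCCO[Si](c2ccccc2)(c2ccccc2)C(C)(C)C)cc1OC | intermediate
23 | tert-butyl (1S,3S,4R)-3-Ar-1-SC-8,8-(ethylenedioxy)-2-oxaspiro[4.5]decane-4-carboxylate (3,4-cis) | O1CCOC12CCC3(CC2)[C@@H](C(=O)OC(C)(C)C)[C@@H](c1ccc(O[Si](C(C)C)(C(C)C)C(C)C)c(OC)c1)O[C@@H]3[C@H](CO[Si](c1ccccc1)(c1ccccc1)C(C)(C)C)Oc1ccc(CCCO[Si](c2ccccc2)(c2ccccc2)C(C)(C)C)cc1OC | intermediate (not isolated)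
24 | tert-butyl (1S,3S,4S)-3-Ar-1-SC-8,8-(ethylenedioxy)-2-oxaspiro[4.5]decane-4-carboxylate (3,4-trans) | O1CCOC12CCC3(CC2)[C@H](C(=O)OC(C)(C)C)[C@@H](c1ccc(O[Si](C(C)C)(C(C)C)C(C)C)c(OC)c1)O[C@@H]3[C@H](CO[Si](c1ccccc1)(c1ccccc1)C(C)(C)C)Oc1ccc(CCCO[Si](c2ccccc2)(c2ccccc2)C(C)(C)C)cc1OC | intermediate
25 | [(1S,3S,4R)-3-Ar-1-SC-8,8-(ethylenedioxy)-2-oxaspiro[4.5]decan-4-yl]methanol | O1CCOC12CCC3(CC2)[C@H](CO)[C@@H](c1ccc(O[Si](C(C)C)(C(C)C)C(C)C)c(OC)c1)O[C@@H]3[C@H](CO[Si](c1ccccc1)(c1ccccc1)C(C)(C)C)Oc1ccc(CCCO[Si](c2ccccc2)(c2ccccc2)C(C)(C)C)cc1OC | intermediate (not isolated)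
26 | (1S,3S,4R)-3-Ar-4-(hydroxymethyl)-1-SC-2-oxaspiro[4.5]decan-8-one | O=C1CCC2(CC1)[C@H](CO)[C@@H](c1ccc(O[Si](C(C)C)(C(C)C)C(C)C)c(OC)c1)O[C@@H]2[C@H](CO[Si](c1ccccc1)(c1ccccc1)C(C)(C)C)Oc1ccc(CCCO[Si](c2ccccc2)(c2ccccc2)C(C)(C)C)cc1OC | intermediate
27 | [(1S,3S,4R)-3-Ar-8-oxo-1-SC-2-oxaspiro[4.5]decan-4-yl]methyl acetate | O=C1CCC2(CC1)[C@H](COC(C)=O)[C@@H](c1ccc(O[Si](C(C)C)(C(C)C)C(C)C)c(OC)c1)O[C@@H]2[C@H](CO[Si](c1ccccc1)(c1ccccc1)C(C)(C)C)Oc1ccc(CCCO[Si](c2ccccc2)(c2ccccc2)C(C)(C)C)cc1OC | intermediate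
28 | [(1S,3S,4R)-3-Ar-8-oxo-1-SC-2-oxaspiro[4.5]deca-6,9-dien-4-yl]methyl acetate | O=C1C=CC2(C=C1)[C@H](COC(C)=O)[C@@H](c1ccc(O[Si](C(C)C)(C(C)C)C(C)C)c(OC)c1)O[C@@H]2[C@H](CO[Si](c1ccccc1)(c1ccccc1)C(C)(C)C)Oc1ccc(CCCO[Si](c2ccccc2)(c2ccccc2)C(C)(C)C)cc1OC | intermediate
29 | (1S,3S,4R)-3-Ar-4-(hydroxymethyl)-1-SC-2-oxaspiro[4.5]deca-6,9-dien-8-one | O=C1C=CC2(C=C1)[C@H](CO)[C@@H](c1ccc(O[Si](C(C)C)(C(C)C)C(C)C)c(OC)c1)O[C@@H]2[C@H](CO[Si](c1ccccc1)(c1ccccc1)C(C)(C)C)Oc1ccc(CCCO[Si](c2ccccc2)(c2ccccc2)C(C)(C)C)cc1OC | intermediate (not isolated)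
30 | (1S,3S,4R,5S,6R)-3-Ar-1-SC-2-oxaspiro[4.5]dec-9-en-8-one with a C4–CH2–O–C6 bridge (cis-fused tricyclic keto ether) | O=C1C=C[C@@]23[C@@H](C1)OC[C@@H]2[C@@H](c1ccc(O[Si](C(C)C)(C(C)C)C(C)C)c(OC)c1)O[C@@H]3[C@H](CO[Si](c1ccccc1)(c1ccccc1)C(C)(C)C)Oc1ccc(CCCO[Si](c2ccccc2)(c2ccccc2)C(C)(C)C)cc1OC | intermediate
31 | 7-hydroxy derivative of 30 (1S,3S,4R,5S,6S; C7 epimers) | O=C1C=C[C@@]23[C@@H](C1O)OC[C@@H]2[C@@H](c1ccc(O[Si](C(C)C)(C(C)C)C(C)C)c(OC)c1)O[C@@H]3[C@H](CO[Si](c1ccccc1)(c1ccccc1)C(C)(C)C)Oc1ccc(CCCO[Si](c2ccccc2)(c2ccccc2)C(C)(C)C)cc1OC | intermediate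
32 | (1S,3S,4R,5S)-3-Ar-7-hydroxy-4-(hydroxymethyl)-1-SC-2-oxaspiro[4.5]deca-6,9-dien-8-one (diosphenol) | OC1=C[C@]2(C=CC1=O)[C@H](CO)[C@@H](c1ccc(O[Si](C(C)C)(C(C)C)C(C)C)c(OC)c1)O[C@@H]2[C@H](CO[Si](c1ccccc1)(c1ccccc1)C(C)(C)C)Oc1ccc(CCCO[Si](c2ccccc2)(c2ccccc2)C(C)(C)C)cc1OC | intermediate (not isolated)
33 | (1S,3S,4R,5S)-3-Ar-4-(hydroxymethyl)-7-methoxy-1-SC-2-oxaspiro[4.5]deca-6,9-dien-8-one | COC1=C[C@]2(C=CC1=O)[C@H](CO)[C@@H](c1ccc(O[Si](C(C)C)(C(C)C)C(C)C)c(OC)c1)O[C@@H]2[C@H](CO[Si](c1ccccc1)(c1ccccc1)C(C)(C)C)Oc1ccc(CCCO[Si](c2ccccc2)(c2ccccc2)C(C)(C)C)cc1OC | intermediate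
34 | (1S,3S,4R,5S)-3-(4-hydroxy-3-methoxyphenyl)-4-(hydroxymethyl)-1-{(1S)-2-hydroxy-1-[4-(3-hydroxypropyl)-2-methoxyphenoxy]ethyl}-7-methoxy-2-oxaspiro[4.5]deca-6,9-dien-8-one | COC1=C[C@]2(C=CC1=O)[C@H](CO)[C@@H](c1ccc(O)c(OC)c1)O[C@@H]2[C@H](CO)Oc1ccc(CCCO)cc1OC | target

## Step count and risk

Total: 20 steps. Longest linear sequence: 16 steps (from 7 through steps 3–8 and 11–20; equally from 1 through steps 1, 2, 5–8 and 11–20).

**Step 13 (key step).** The most likely failure is insertion into the wrong benzylic hydrogen, giving the C3 epimer with the aryl group cis to the C1 chain. A chair-like transition state with both substituents equatorial favours that epimer, and only the catalyst opposes it. The hand of the catalyst is not assigned in advance and is the first variable to test. Lesser risks are insertion at the C2′ C–H and cycloaddition to the electron-rich arene.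
Fallback: ring A is closed through O2–C3 instead of C3–C4. Alcohol 16 is silylated (Et3SiOTf, 2,6-lutidine) to the triethylsilyl ether F1. Its lithium ester enolate (LiN(i-Pr)2, THF, −78 °C) is added to 3-methoxy-4-(triisopropylsilyloxy)benzaldehyde F2, made from 18 with MnO2, to give the beta-hydroxy ester F3. Camphorsulfonic acid in CH2Cl2 removes the triethylsilyl group and ionises the benzylic alcohol, and the C1 hydroxyl captures the stabilised cation to close the tetrahydrofuran under thermodynamic control. Equilibration with KOt-Bu in t-BuOH as in step 13 returns to 24.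

**Step 11.** Capture of the benzylic cation by the neopentyl-type C1 hydroxyl may be slow. That would allow Friedel–Crafts benzylation of the electron-rich aryl ether ring, rearrangement of the imidate to the N-benzyl amide, or acid-induced lactonisation of the gamma-hydroxy ester.
Fallback: the alkylation is changed from acid-catalysed imidate transfer to silver-assisted halide displacement in the absence of free acid. Alcohol 18 is converted (CBr4, PPh3) into 4-(bromomethyl)-2-methoxy-1-(triisopropylsilyloxy)benzene F4, which alkylates 16 with AgOTf and 2,6-di-tert-butyl-4-methylpyridine in CH2Cl2 to rejoin the route at 20.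

**Step 12.** C-Benzoylation of the enolate and diazo transfer both take place at a carbon next to the quaternary C5, so either may stall for steric reasons.
Fallback: the diazo group is made from a ketone instead. The enolate of 20 is hydroxylated with 2-(phenylsulfonyl)-3-phenyloxaziridine to the alpha-hydroxy ester F5. Swern oxidation gives the alpha-keto ester F6, and condensation with tosylhydrazide gives the tosylhydrazone F7. Et3N then effects the Bamford–Stevens elimination to 22.

**Step 16.** Over-oxidation is the main risk: single-electron oxidation of the two electron-rich arenes or their benzylic positions. The reaction may also stall at the mono-enone.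
Fallback: two Saegusa–Ito cycles replace the iodine oxidant. Ketone 27 gives (Me3SiOTf, Et3N) the trimethylsilyl enol ether F8, and Pd(OAc)2 in MeCN gives the mono-enone F9. A second silylation gives the trimethylsilyl dienol ether F10, and Pd(OAc)2 again gives 28.

**Step 19.** The beta-elimination may stop at an unfavourable equilibrium if the diosphenol is not acidic enough to drive it, and C-methylation of the diosphenolate could compete.
Fallback: the order is reversed and the ring opening is made irreversible by silyl trapping. Ketol 31 is O-methylated (MeOTf, 2,6-di-tert-butyl-4-methylpyridine) to the alpha-methoxy ketone F11. Treatment with t-BuMe2SiOTf and Et3N opens the ether by silyl-assisted beta-elimination to the C4 tert-butyldimethylsilyloxymethyl methoxy dienone F12. The conditions of step 20 then remove all four silyl groups and give 34.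

## Further compounds

F1 | step 13 | triethylsilyl ether of 16 (C1–O–SiEt3) | CC(C)(C)OC(=O)CC1(CCC2(CC1)OCCO2)[C@H](O[Si](CC)(CC)CC)[C@H](CO[Si](c1ccccc1)(c1ccccc1)C(C)(C)C)Oc1ccc(CCCO[Si](c2ccccc2)(c2ccccc2)C(C)(C)C)cc1OC
F2 | step 13 | 3-methoxy-4-(triisopropylsilyloxy)benzaldehyde | COc1cc(C=O)ccc1O[Si](C(C)C)(C(C)C)C(C)C
F3 | step 13 | tert-butyl 3-hydroxy-3-Ar-propanoate carrying the ring of F1 at C2 (diastereomer mixture at the two new centres) | CC(C)(C)OC(=O)C(C(O)c1ccc(O[Si](C(C)C)(C(C)C)C(C)C)c(OC)c1)C1(CCC2(CC1)OCCO2)[C@H](O[Si](CC)(CC)CC)[C@H](CO[Si](c1ccccc1)(c1ccccc1)C(C)(C)C)Oc1ccc(CCCO[Si](c2ccccc2)(c2ccccc2)C(C)(C)C)cc1OC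
F4 | step 11 | 4-(bromomethyl)-2-methoxy-1-(triisopropylsilyloxy)benzene | COc1cc(CBr)ccc1O[Si](C(C)C)(C(C)C)C(C)C
F5 | step 12 | alpha-hydroxy ester from 20 (both epimers) | CC(C)(C)OC(=O)C(O)C1(CCC2(CC1)OCCO2)[C@H](OCc1ccc(O[Si](C(C)C)(C(C)C)C(C)C)c(OC)c1)[C@H](CO[Si](c1ccccc1)(c1ccccc1)C(C)(C)C)Oc1ccc(CCCO[Si](c2ccccc2)(c2ccccc2)C(C)(C)C)cc1OC
F6 | step 12 | alpha-keto ester from 20 | CC(C)(C)OC(=O)C(=O)C1(CCC2(CC1)OCCO2)[C@H](OCc1ccc(O[Si](C(C)C)(C(C)C)C(C)C)c(OC)c1)[C@H](CO[Si](c1ccccc1)(c1ccccc1)C(C)(C)C)Oc1ccc(CCCO[Si](c2ccccc2)(c2ccccc2)C(C)(C)C)cc1OC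
F7 | step 12 | tosylhydrazone of F6 | CC(C)(C)OC(=O)C(=NNS(=O)(=O)c1ccc(C)cc1)C1(CCC2(CC1)OCCO2)[C@H](OCc1ccc(O[Si](C(C)C)(C(C)C)C(C)C)c(OC)c1)[C@H](CO[Si](c1ccccc1)(c1ccccc1)C(C)(C)C)Oc1ccc(CCCO[Si](c2ccccc2)(c2ccccc2)C(C)(C)C)cc1OC
F8 | step 16 | trimethylsilyl enol ether of 27 (C5 epimers) | C[Si](C)(C)OC1=CCC2(CC1)[C@H](COC(C)=O)[C@@H](c1ccc(O[Si](C(C)C)(C(C)C)C(C)C)c(OC)c1)O[C@@H]2[C@H](CO[Si](c1ccccc1)(c1ccccc1)C(C)(C)C)Oc1ccc(CCCO[Si](c2ccccc2)(c2ccccc2)C(C)(C)C)cc1OC
F9 | step 16 | mono-enone acetate (2-oxaspiro[4.5]dec-6-en-8-one, C5 epimers) | O=C1C=CC2(CC1)[C@H](COC(C)=O)[C@@H](c1ccc(O[Si](C(C)C)(C(C)C)C(C)C)c(OC)c1)O[C@@H]2[C@H](CO[Si](c1ccccc1)(c1ccccc1)C(C)(C)C)Oc1ccc(CCCO[Si](c2ccccc2)(c2ccccc2)C(C)(C)C)cc1OC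
F10 | step 16 | trimethylsilyl dienol ether of F9 (C5 epimers) | C[Si](C)(C)OC1=CCC2(C=C1)[C@H](COC(C)=O)[C@@H](c1ccc(O[Si](C(C)C)(C(C)C)C(C)C)c(OC)c1)O[C@@H]2[C@H](CO[Si](c1ccccc1)(c1ccccc1)C(C)(C)C)Oc1ccc(CCCO[Si](c2ccccc2)(c2ccccc2)C(C)(C)C)cc1OC
F11 | step 19 | 7-methoxy derivative of 30 (C7 epimers) | O=C1C=C[C@@]23[C@@H](C1OC)OC[C@@H]2[C@@H](c1ccc(O[Si](C(C)C)(C(C)C)C(C)C)c(OC)c1)O[C@@H]3[C@H](CO[Si](c1ccccc1)(c1ccccc1)C(C)(C)C)Oc1ccc(CCCO[Si](c2ccccc2)(c2ccccc2)C(C)(C)C)cc1OC
F12 | step 19 | C4 tert-butyldimethylsilyl ether of 33 | COC1=C[C@]2(C=CC1=O)[C@H](CO[Si](C)(C)C(C)(C)C)[C@@H](c1ccc(O[Si](C(C)C)(C(C)C)C(C)C)c(OC)c1)O[C@@H]2[C@H](CO[Si](c1ccccc1)(c1ccccc1)C(C)(C)C)Oc1ccc(CCCO[Si](c2ccccc2)(c2ccccc2)C(C)(C)C)cc1OC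
A1 | alternative 1 | trans-4-[(tert-butyldimethylsilyloxy)methyl]-5-[3-methoxy-4-(triisopropylsilyloxy)phenyl]-3-methylidenedihydrofuran-2(3H)-one | C=C1[C@H](CO[Si](C)(C)C(C)(C)C)[C@@H](c2ccc(O[Si](C(C)C)(C(C)C)C(C)C)c(OC)c2)OC1=O
A2 | alternative 1 | (E)-1-methoxy-3-(trimethylsilyloxy)buta-1,3-diene | CO/C=C/C(=C)O[Si](C)(C)C
A3 | alternative 1 | 4-[(tert-butyldimethylsilyloxy)methyl]-3-[3-methoxy-4-(triisopropylsilyloxy)phenyl]-2-oxaspiro[4.5]dec-6-ene-1,8-dione | O=C1CC[C@]2(C=C1)[C@H](CO[Si](C)(C)C(C)(C)C)[C@@H](c1ccc(O[Si](C(C)C)(C(C)C)C(C)C)c(OC)c1)OC2=O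
A4 | alternative 2 | 4-[(tert-butyldimethylsilyloxy)methyl]-7-methoxy-3-[3-methoxy-4-(triisopropylsilyloxy)phenyl]-8-oxo-2-oxaspiro[4.5]deca-6,9-dien-1-yl acetate (anomers) | COC1=C[C@]2(C=CC1=O)[C@H](CO[Si](C)(C)C(C)(C)C)[C@@H](c1ccc(O[Si](C(C)C)(C(C)C)C(C)C)c(OC)c1)OC2OC(C)=O
A5 | alternative 2 | ethyl diazoacetate | CCOC(=O)C=[N+]=[N-]
A6 | alternative 2 | 4-[3-(tert-butyldimethylsilyloxy)propyl]-2-methoxyphenol | COc1cc(CCCO[Si](C)(C)C(C)(C)C)ccc1O
A7 | alternative 2 | ethyl 2-{4-[3-(tert-butyldimethylsilyloxy)propyl]-2-methoxyphenoxy}-2-(spiro dienone-1-yl)acetate | COC1=C[C@]2(C=CC1=O)[C@H](CO[Si](C)(C)C(C)(C)C)[C@@H](c1ccc(O[Si](C(C)C)(C(C)C)C(C)C)c(OC)c1)O[C@@H]2[C@H](C(=O)OCC)Oc1ccc(CCCO[Si](C)(C)C(C)(C)C)cc1OC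
A8 | alternative 3 | trans-1-[3-methoxy-4-(triisopropylsilyloxy)phenyl]-2-[(triethylsilyloxy)methyl]spiro[2.5]octa-4,7-dien-6-one | O=C1C=CC2(C=C1)[C@H](CO[Si](CC)(CC)CC)[C@H]2c1ccc(O[Si](C(C)C)(C(C)C)C(C)C)c(OC)c1
A9 | alternative 3 | 3-(tert-butyldimethylsilyloxy)-2-oxopropanal | O=CC(=O)CO[Si](C)(C)C(C)(C)C
A10 | alternative 3 | 1-[2-(tert-butyldimethylsilyloxy)acetyl]-3-[3-methoxy-4-(triisopropylsilyloxy)phenyl]-4-[(triethylsilyloxy)methyl]-2-oxaspiro[4.5]deca-6,9-dien-8-one | O=C1C=CC2(C=C1)[C@H](CO[Si](CC)(CC)CC)[C@@H](c1ccc(O[Si](C(C)C)(C(C)C)C(C)C)c(OC)c1)O[C@@H]2C(=O)CO[Si](C)(C)C(C)(C)C
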